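**Structural features**

The target is a daucane-type diester: a trans-fused bicyclo[5.3.0]decene in which the cyclopentane C1–C2–C3–C4–C10 and the cycloheptene C4–C5–C6–C7–C8–C9–C10 share the C4–C10 bond. Five stereocentres sit together: quaternary C10 (methyl) lies between C1 (acetoxy, anti to the methyl) and C4 (ring-fusion H, anti to the methyl), and C4 lies between the tertiary carbinol C3 (OH syn to the C10 methyl, isopropyl anti) and C5 (4-hydroxybenzoyloxy, syn to H-4). C7=C8 is a trisubstituted olefin separated from C5 only by the methylene C6. The fragile points are these: the tertiary C3 hydroxyl is β to both C1 and C5, so any ketone stage at C1 or C5 is an aldol open to dehydration or retro-aldol cleavage; a C5 ketone has C7=C8 in the β,γ position and can pull it into conjugation; two different esters and a free phenol rule out strong base, hydride or hydrogenolysis at the end. The real difficulty is the absolute configuration of quaternary C10, its relay to C1, C3, C4 and C5, and the distinction of the two secondary oxygens (acetate at C1, aroyl ester at C5) beside a free tertiary hydroxyl. The key step exploits the 1,4-relationship of the C5 oxygen and the C7=C8 olefin around C6 in the seven-membered ring: this is a cyclohepta-1,4-diene whose C4=C5 bond is an enol ether, so the ring divides into the four-carbon 2-oxy diene C6=C5(O)–C4=C10 standing on the five-membered ring and the three-carbon vinylcarbene C7(–C8=C9), and closure at C10 creates the quaternary centre.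

**Logic of the disconnections**

28 is cut at the aryl O–Si bond to 27, and 27 at the C5–O acyl bond to 22 and 25 (25 comes from 23 by silylation). The phenol must be masked so that the acid partner cannot acylate itself; the cut removes the whole aromatic ester and makes the end convergent. The forward acylation must find only one reactive hydroxyl, which holds because C1 is already acetylated and the C3 hydroxyl is tertiary.

22 is cut at the C5–H bond to 21. The β-oriented C3 hydroxyl sits under C5 and can deliver hydride to the β face, giving the 5α-alcohol; an external hydride would approach from the open α face and give the other epimer. The gain is one stereocentre; the demand is a reduction that is strictly intramolecular and mild enough for an aldol.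

21 is cut at the C4–H bond and the C5 carbonyl to the enol ether 20, and 20 at the acetyl C–O bond to 19. The enol ether is the form in which the annulation leaves C5, and acetylating C1 before C5 is unmasked separates the two secondary hydroxyls in time. The demand is hydrolysis without ionising the neighbouring tertiary alcohol, with C4 settling to the trans ring fusion.

19 is cut at the C3–isopropyl bond to 18. With a carbonyl at C3 the isopropyl group enters as the nucleophile from the face opposite the C10 methyl, which leaves the hydroxyl syn to the methyl as required; oxygen delivered to an isopropyl-bearing olefin would come from the same open face and give the wrong epimer. The gain is three carbons and the C3 stereocentre; the demand is 1,2-addition to a hindered, electron-rich carbonyl without enolisation.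

18 is cut at the C1–O bond to the enone 16, and 16 at the C1=C2 unsaturation to 15. An oxygen trans to the C10 methyl at C1 is what a heteroatom nucleophile adding to the enone β-carbon anti to that methyl gives. The demand is that no second Michael acceptor is present, so the ester must be gone before this point.

15 is traced through 13 and 12 to 11: the C7 methyl goes back to the ester, and the silyl dienol ether to the C3 ketone. The ester is needed as the acceptor of the carbenoid. The silyl dienol ether does double duty, shielding the ketone from two hydride steps and serving as the dehydrogenation substrate. The demand is kinetic enolisation at C2.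

11 is cut at C6–C7 and C9–C10 (with C5–C7 as a transient bond) to 5 and 9. This is the strategic cut: one operation makes the seven-membered ring, the quaternary stereocentre, C7=C8 and the masked C5 oxygen from two small achiral pieces. In 5 the ring carbonyl stands on C3, next to the internal diene carbon C4. An isomer of 5 with the carbonyl on C1 would undergo the same annulation with the same bonds and the same ring, but its product would need oxygen put onto C3 from the hindered face and a late directed reduction at C1 running at the same time as that at C5. With the carbonyl on C3 the enol ether of 5 is only cross-conjugated and stays nucleophilic, 11 is a robust vinylogous ester, and both C3 and C1 are later reached by nucleophiles entering anti to the C10 methyl. The carbon skeletons of 5 and 11 are unchanged by this placement. The demands are attack on the ethoxyvinyl bond only, a cis-divinylcyclopropane of one absolute configuration, and a Cope closure at a fully substituted terminus.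

5 is cut at the C4–C5 bond to 3 and 4 (cross-coupling of a vinyl bromide with a vinylstannane), and 3 at the C–Br bond to 1. The demand is coupling at a tetrasubstituted vinyl bromide under conditions that spare the acid-labile ethoxy diene.

9 is traced through 8 and 7 to 6: dehydration, ketone reduction, diazo transfer. The vinyl group is made last because 9 does not keep.

**Other disconnections considered**

Alternative 1: The cut is the transannular C4–C10 bond together with the C3–O bond, back to the all-cis epoxy cyclodecadiene A2. Forward, acid opens the oxirane at tertiary C10, C4 of the C3=C4 olefin attacks across the ring with inversion at C10, and water traps the C3 cation on the opposite face to give diol A1. In its favour, one step makes both rings, the ring-fusion bond and three stereocentres (C3, C4, C10), and A1 already carries free C1 and C3 hydroxyls distinct from the silylated C5 oxygen. Only about four steps would follow, against twelve after the chosen key step; on this point the alternative is the better plan. Against it, A2 is the hard part: a ten-membered ring with two cis olefins, a cis-epoxide of one absolute configuration and a C5 stereocentre must be closed and kept from reacting early. The outcome then depends on which ring conformer reacts, the allylic C5 silyloxy group deactivates the nucleophilic olefin, and the C3 cation may lose a proton or shift hydride instead of taking up water. Both plans create the quaternary centre in the ring-forming event. The cationic cascade is steered by substrate conformation, the chosen sequence by a catalyst and a cyclic transition state, which is the more predictable control. In step count the alternative should win after its key step and lose before it, so no overall saving is expected.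

Alternative 2: The cuts are C1–C10 and C3–C4: the cyclopentane is annulated onto the achiral dienone A4 with the nitro ketone A5. Forward, a cinchona-derived primary amine with an acid forms the iminium ion of A4, the nitronate carbon C1 adds to one of the two homotopic β-carbons (C10), and the resulting enamine carbon C4 adds to the isopropyl ketone C3 to give A3. In its favour, it is highly convergent, both partners are simple, no metal is needed, and C3 arrives as the finished isopropyl carbinol together with C4 and C10. On convergence and on the construction of C3 it is the better plan, and as an asymmetric catalytic step it is the equal of the chosen one. Against it, conjugate addition that creates a quaternary centre on a β,β-disubstituted enone is the hardest case for iminium catalysis, and the aldol onto a hindered isopropyl ketone is reversible. Turning the nitro group into the C1 carbonyl beside a tertiary aldol invites retro-aldol cleavage. A3 also has its olefin at C6=C7, conjugated with C5, so a shift against the thermodynamic gradient to C7=C8 would be needed, whereas the chosen key step delivers C7=C8 in place. Structurally this alternative builds the five-membered ring onto the seven, the chosen plan the reverse. The step count to A3 is clearly lower, but the steps after A3 look less secure than those after 11.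

Alternative 3: The cut is C5–C6: the homoallylic alcohol C5(OH)–C6–C7=C8 is traced to an α-alkoxy carbanion of an allylic ether, the bicyclic stannyl tetrahydropyran A7. Forward, an alkyllithium exchanges tin for lithium and the C5 carbanion bonds to C6 of the isopropenyl group as the C8–O bond breaks, enlarging the six-membered ether to the seven-membered carbocycle A6. In its favour, one step forms the ring, the C5 carbinol (by transfer from the stannane centre) and the trisubstituted C7=C8, and C5 emerges as the only free hydroxyl while C1 and C3 carry two different silyl groups. On the distinction of the three oxygens it is the better plan, and as a sigmatropic ring enlargement it is mechanistically the equal of the chosen Cope step. Against it, A7 needs all four cyclopentane stereocentres (C1, C3, C4, C10) plus the stannane centre and the C8 centre before the key step, made without help from the seven-membered ring; the anion may also undergo a 1,2-shift or simple protonation. The chosen plan puts ring construction early on achiral pieces and pays afterwards; this alternative pays before, and its linear sequence to A7 is expected to be the longer.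

Key step: step 6

Remark (numbering and descriptors): all bicyclic compounds carry the numbering C1–C10 used above; β is the face of the C10 methyl group, α the opposite face; absolute configuration is that of the SMILES strings.

Remark (sense of induction): the cyclopropanation is assumed to follow the established model for dirhodium prolinates, in which the S catalyst converts styrene and methyl phenyldiazoacetate into the (1R,2S) cyclopropane; applied to 5 and relayed through the boat Cope transition state, that model calls for the S catalyst, Rh2(S-DOSP)4 (dirhodium tetrakis[(S)-N-(4-dodecylphenylsulfonyl)prolinate]); should the 1,1-disubstituted enol ether respond in the opposite sense, the R catalyst is used and nothing else changes.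

**Route**

Step 1
Reactants: 1 3-methylcyclopent-2-en-1-one
Product: 3 2-bromo-3-methylcyclopent-2-en-1-one, via dibromide 2 (not isolated)
Conditions: Br2, CH2Cl2, 0 °C; then Et3N, 0 °C → rt
Reagents that add atoms: bromine, BrBr
Why: Bromine adds across the enone and base removes HBr from the α-position (bromination–dehydrobromination of an enone), giving the α-bromoenone; no stereocentre remains.

Step 2
Reactants: 3 2-bromo-3-methylcyclopent-2-en-1-one; 4 tributyl(1-ethoxyvinyl)stannane
Product: 5 2-(1-ethoxyvinyl)-3-methylcyclopent-2-en-1-one
Conditions: Pd(PPh3)4 (5 mol%), CuI (10 mol%), CsF (2 equiv), DMF, 45 °C; chromatography on Et3N-deactivated silica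
Reagents that add atoms: none
Why: Stille coupling of an α-bromoenone with a vinylstannane; CuI and fluoride speed transmetalation at the fully substituted vinyl bromide so that the acid-labile 2-ethoxy diene forms below 50 °C.

Step 3
Reactants: 6 methyl acetoacetate
Product: 7 methyl 2-diazo-3-oxobutanoate
Conditions: 4-acetamidobenzenesulfonyl azide, Et3N, MeCN, 0 °C → rt
Reagents that add atoms: 4-acetamidobenzenesulfonyl azide, CC(=O)Nc1ccc(cc1)S(=O)(=O)N=[N+]=[N-]
Why: Regitz diazo transfer to the activated methylene of a β-keto ester.

Step 4
Reactants: 7 methyl 2-diazo-3-oxobutanoate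
Product: 8 methyl 2-diazo-3-hydroxybutanoate (racemic)
Conditions: NaBH4, MeOH, 0 °C
Reagents that add atoms: none
Why: Borohydride reduces the ketone but neither the ester nor the acceptor-stabilised diazo group; the racemic carbinol centre is destroyed in the next step.

Step 5
Reactants: 8 methyl 2-diazo-3-hydroxybutanoate
Product: 9 methyl 2-diazobut-3-enoate
Conditions: POCl3, Et3N, CH2Cl2, 0 °C; used at once as a cold hydrocarbon solution
Reagents that add atoms: none
Why: Phosphorylation of the alcohol and E2 elimination (dehydration of a β-hydroxy diazo ester) give the vinyldiazoacetate, which cyclises to a pyrazole on standing and is therefore used immediately.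

Step 6
Reactants: 5 2-(1-ethoxyvinyl)-3-methylcyclopent-2-en-1-one; 9 methyl 2-diazobut-3-enoate
Product: 11 methyl 5-ethoxy-10β-methyl-3-oxobicyclo[5.3.0]deca-4,7-diene-7-carboxylate, via cis-divinylcyclopropane 10 (not isolated)
Conditions: Rh2(S-DOSP)4 (1 mol%), 9 (2 equiv) added over 3 h, 2,2-dimethylbutane–toluene 4:1, −40 °C → rt; then toluene, 80 °C, 2 h
Reagents that add atoms: none
Why: Loss of dinitrogen from 9 gives a donor/acceptor dirhodium vinylcarbenoid that adds in a concerted, asynchronous [2+1] carbene transfer (three-membered ring closure) to the terminal ethoxyvinyl bond of 5, forming C6–C7 and the transient C5–C7 bond of cis-divinylcyclopropane 10. On warming, 10 undergoes a Cope rearrangement through a boat transition state, a [3,3]-sigmatropic enlargement of the three-membered ring (overall a formal [4+3] cycloaddition) in which C9–C10 forms, C5–C7 breaks and the seven-membered ring closes. The closest known reaction type is the tandem cyclopropanation/Cope rearrangement of vinyldiazoacetates with 2-alkoxy- and 2-silyloxy-1,3-dienes under dirhodium tetraprolinate catalysis. Site selectivity is secured because the ethoxyvinyl bond is the only electron-rich, unhindered olefin (it is cross-conjugated with the carbonyl and not deactivated by it), whereas the ring olefin is tetrasubstituted and acceptor-bound. The one new stereocentre, C10, is set by the catalyst: the prolinate ligands choose the face of the carbenoid attacked by C6 and so fix C7 of 10, and the boat geometry, with the C10 methyl as the inward substituent and C1 outward, transfers this to C10. The step needs the cyclopentenyl group cis to the vinyl group in 10; the usual preference of donor/acceptor carbenoids to place the π-substituent of the alkene cis to the donor provides it, and the ethoxy/ester push–pull cyclopropane can epimerise at C5 on heating if it does not. Hydrocarbon solvent and slow addition suppress attack of the enol ether at the vinyl terminus C9 of the carbenoid and carbene dimerisation. Because 11 is a vinylogous ester, the rearrangement gains conjugation as well as strain release, which helps the crowded closure at the fully substituted terminus.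

Step 7
Reactants: 11 methyl 5-ethoxy-10β-methyl-3-oxobicyclo[5.3.0]deca-4,7-diene-7-carboxylate
Product: 12 methyl 3-(tert-butyldimethylsilyloxy)-5-ethoxy-10β-methylbicyclo[5.3.0]deca-2,4,7-triene-7-carboxylate
Conditions: LiN(i-Pr)2 (1.1 equiv), THF, −78 °C; TBSOTf (1.15 equiv), −78 °C; Et3N, pH 7 work-up
Reagents that add atoms: tert-butyldimethylsilyl trifluoromethanesulfonate, CC(C)(C)[Si](C)(C)OS(=O)(=O)C(F)(F)F
Why: Kinetic α′-deprotonation of a vinylogous ester at the C2 methylene and O-silylation give the silyl dienol ether, which masks the ketone against the two hydride steps and is the substrate for the later dehydrogenation.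

Step 8
Reactants: 12 methyl 3-(tert-butyldimethylsilyloxy)-5-ethoxy-10β-methylbicyclo[5.3.0]deca-2,4,7-triene-7-carboxylate
Product: 13 3-(tert-butyldimethylsilyloxy)-5-ethoxy-7-(hydroxymethyl)-10β-methylbicyclo[5.3.0]deca-2,4,7-triene
Conditions: i-Bu2AlH (2.5 equiv), CH2Cl2, −78 °C; Rochelle salt
Reagents that add atoms: none
Why: 1,2-Reduction of the conjugated ester to the allylic alcohol by a dialkylaluminium hydride; the two enol ethers offer no electrophilic site.

Step 9
Reactants: 13 3-(tert-butyldimethylsilyloxy)-5-ethoxy-7-(hydroxymethyl)-10β-methylbicyclo[5.3.0]deca-2,4,7-triene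
Product: 15 3-(tert-butyldimethylsilyloxy)-5-ethoxy-7,10β-dimethylbicyclo[5.3.0]deca-2,4,7-triene, via allylic mesylate 14 (not isolated)
Conditions: MsCl, Et3N, THF, −40 °C; then LiEt3BH, −40 → 0 °C
Reagents that add atoms: none
Why: Sulfonylation of the primary allylic alcohol and SN2 hydride displacement at the unhindered primary carbon (not SN2′ at C8) leave the C7 methyl with C7=C8 in place (two-stage deoxygenation of an allylic alcohol).

Step 10
Reactants: 15 3-(tert-butyldimethylsilyloxy)-5-ethoxy-7,10β-dimethylbicyclo[5.3.0]deca-2,4,7-triene
Product: 16 5-ethoxy-7,10β-dimethylbicyclo[5.3.0]deca-1,4,7-trien-3-one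
Conditions: Pd(OAc)2 (1.1 equiv), MeCN, rt → 40 °C
Reagents that add atoms: none
Why: Saegusa–Ito oxidation: palladation of the silyl enol ether at C2 and β-hydride elimination from C1 (C10 is quaternary) give the C1=C2 enone cross-conjugated with the vinylogous ester.

Step 11
Reactants: 16 5-ethoxy-7,10β-dimethylbicyclo[5.3.0]deca-1,4,7-trien-3-one
Product: 18 5-ethoxy-1α-hydroxy-7,10β-dimethylbicyclo[5.3.0]deca-4,7-dien-3-one, via pinacol boronate 17 (not isolated)
Conditions: B2pin2 (1.1 equiv), CuCl (10 mol%), NaOt-Bu (15 mol%), Xantphos (10 mol%), MeOH (2 equiv), THF, 0 °C → rt; then NaBO3·4H2O (3 equiv), THF–H2O 1:1, rt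
Reagents that add atoms: sodium perborate (oxygen of the C1 hydroxyl), [Na+].[Na+].O[B-]1(O)OO[B-](O)(O)OO1
Why: Copper-catalysed conjugate borylation of a cyclic enone, then oxidation of the C–B bond with retention; the boryl copper adds to C1, the only unsubstituted β-carbon (C5 bears ethoxy and is fully substituted), from the α face opposite the pseudoaxial C10 methyl, which sets C1.

Step 12
Reactants: 18 5-ethoxy-1α-hydroxy-7,10β-dimethylbicyclo[5.3.0]deca-4,7-dien-3-one
Product: 19 5-ethoxy-3α-isopropyl-7,10β-dimethylbicyclo[5.3.0]deca-4,7-diene-1α,3β-diol
Conditions: i-PrMgCl (4 equiv), CeCl3 (4 equiv, dried), THF, −78 → −40 °C; pH 7 phosphate quench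
Reagents that add atoms: isopropylmagnesium chloride, CC(C)[Mg]Cl
Why: 1,2-Addition of an organocerium reagent, which suppresses enolisation and β-hydride reduction, to the vinylogous ester carbonyl; attack anti to the C10 methyl, reinforced by the α-oriented C1 alkoxide that binds the metal, puts isopropyl α and the C3 hydroxyl β.

Step 13
Reactants: 19 5-ethoxy-3α-isopropyl-7,10β-dimethylbicyclo[5.3.0]deca-4,7-diene-1α,3β-diol
Product: 20 1α-acetoxy-5-ethoxy-3α-isopropyl-7,10β-dimethylbicyclo[5.3.0]deca-4,7-dien-3β-ol
Conditions: Ac2O, pyridine, DMAP (cat.), CH2Cl2, 0 °C → rt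
Reagents that add atoms: acetic anhydride, CC(=O)OC(C)=O
Why: Acylation of the secondary alcohol; the hindered tertiary alcohol does not react, and the basic medium protects the acid-labile enol ether.

Step 14
Reactants: 20 1α-acetoxy-5-ethoxy-3α-isopropyl-7,10β-dimethylbicyclo[5.3.0]deca-4,7-dien-3β-ol
Product: 21 1α-acetoxy-3β-hydroxy-3α-isopropyl-7,10β-dimethyl-4αH-bicyclo[5.3.0]dec-7-en-5-one
Conditions: AcOH–NaOAc buffer (1 M, pH 4.5), THF–H2O 2:1, 0 °C → rt
Reagents that add atoms: water, O
Why: Enol ether hydrolysis through rate-limiting protonation at C4, which is general-acid catalysed and so runs in a weak-acid buffer where specific-acid ionisation of the tertiary alcohol is slow (the planar alkoxyallyl cation would also force isopropyl against ethoxy); C4 equilibrates through the enol to the trans-fused ketone with H α, in which C5 lies cis to the small hydroxyl and not to isopropyl.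

Step 15
Reactants: 21 1α-acetoxy-3β-hydroxy-3α-isopropyl-7,10β-dimethyl-4αH-bicyclo[5.3.0]dec-7-en-5-one
Product: 22 1α-acetoxy-3α-isopropyl-7,10β-dimethyl-4αH-bicyclo[5.3.0]dec-7-ene-3β,5α-diol
Conditions: Me4NBH(OAc)3 (5 equiv), MeCN–AcOH 1:1, −30 → −10 °C
Reagents that add atoms: none
Why: Evans–Saksena reduction: the C3 hydroxyl exchanges onto boron and delivers hydride intramolecularly to the β face of C5, giving the 5α-alcohol (1,3-anti to the C3 hydroxyl); the reagent does not reduce ketones intermolecularly and spares the acetate.

Step 16
Reactants: 23 4-hydroxybenzoic acid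
Product: 25 4-(tert-butyldimethylsilyloxy)benzoic acid, via bis-silyl derivative 24 (not isolated)
Conditions: TBSCl (2.3 equiv), imidazole, DMF, rt; then AcOH–THF–H2O, rt
Reagents that add atoms: tert-butyldimethylsilyl chloride, CC(C)(C)[Si](C)(C)Cl
Why: Silylation of both acidic hydroxyls and selective hydrolysis of the far more labile silyl ester leave the phenol protected and the acid free.

Step 17
Reactants: 22 1α-acetoxy-3α-isopropyl-7,10β-dimethyl-4αH-bicyclo[5.3.0]dec-7-ene-3β,5α-diol; 25 4-(tert-butyldimethylsilyloxy)benzoic acid
Product: 27 1α-acetoxy-3β-hydroxy-3α-isopropyl-7,10β-dimethyl-4αH-bicyclo[5.3.0]dec-7-en-5α-yl 4-(tert-butyldimethylsilyloxy)benzoate, via aroyl chloride 26 (not isolated)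
Conditions: 25, (COCl)2, DMF (cat.), CH2Cl2, 0 °C → rt, evaporate; then 22, Et3N, DMAP (1 equiv), CH2Cl2, rt → 40 °C
Reagents that add atoms: none
Why: Acyl chloride formation and DMAP-catalysed acylation of the only secondary hydroxyl; the tertiary C3 hydroxyl is inert, and the C1 acetate, trans to it, cannot migrate.

Step 18
Reactants: 27 1α-acetoxy-3β-hydroxy-3α-isopropyl-7,10β-dimethyl-4αH-bicyclo[5.3.0]dec-7-en-5α-yl 4-(tert-butyldimethylsilyloxy)benzoate
Product: 28 1α-acetoxy-3β-hydroxy-3α-isopropyl-7,10β-dimethyl-4αH-bicyclo[5.3.0]dec-7-en-5α-yl 4-hydroxybenzoate
Conditions: KHF2 (2.5 equiv), MeOH, rt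
Reagents that add atoms: none
Why: Fluoride cleavage of an aryl silyl ether, far faster than attack on alkyl esters in this near-neutral medium, frees the phenol without transesterification.

**Compound list**

1 | 3-methylcyclopent-2-en-1-one | CC1=CC(=O)CC1 | starting material
2 | trans-2,3-dibromo-3-methylcyclopentan-1-one (racemic, one enantiomer drawn; not isolated) | C[C@]1(Br)CCC(=O)[C@@H]1Br | intermediate
3 | 2-bromo-3-methylcyclopent-2-en-1-one | CC1=C(Br)C(=O)CC1 | intermediate
4 | tributyl(1-ethoxyvinyl)stannane | CCCC[Sn](CCCC)(CCCC)C(=C)OCC | starting material
5 | 2-(1-ethoxyvinyl)-3-methylcyclopent-2-en-1-one | CCOC(=C)C1=C(C)CCC1=O | intermediate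
6 | methyl acetoacetate | COC(=O)CC(C)=O | starting material
7 | methyl 2-diazo-3-oxobutanoate | COC(=O)C(=[N+]=[N-])C(C)=O | intermediate
8 | methyl 2-diazo-3-hydroxybutanoate (racemic) | COC(=O)C(=[N+]=[N-])C(C)O | intermediate
9 | methyl 2-diazobut-3-enoate | COC(=O)C(=[N+]=[N-])C=C | intermediate
10 | methyl 2-ethoxy-1-ethenyl-2-(2-methyl-5-oxocyclopent-1-en-1-yl)cyclopropane-1-carboxylate, ethenyl and cyclopentenyl groups cis (not isolated) | C=C[C@@]1(C(=O)OC)C[C@@]1(OCC)C2=C(C)CCC2=O | intermediate
11 | methyl 5-ethoxy-10β-methyl-3-oxobicyclo[5.3.0]deca-4,7-diene-7-carboxylate | C1CC(=O)C2=C(OCC)CC(C(=O)OC)=CC[C@@]12C | intermediate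
12 | methyl 3-(tert-butyldimethylsilyloxy)-5-ethoxy-10β-methylbicyclo[5.3.0]deca-2,4,7-triene-7-carboxylate | C1C=C(O[Si](C)(C)C(C)(C)C)C2=C(OCC)CC(C(=O)OC)=CC[C@@]12C | intermediate
13 | 3-(tert-butyldimethylsilyloxy)-5-ethoxy-7-(hydroxymethyl)-10β-methylbicyclo[5.3.0]deca-2,4,7-triene | C1C=C(O[Si](C)(C)C(C)(C)C)C2=C(OCC)CC(CO)=CC[C@@]12C | intermediate
14 | methanesulfonate of 13 (not isolated) | C1C=C(O[Si](C)(C)C(C)(C)C)C2=C(OCC)CC(COS(C)(=O)=O)=CC[C@@]12C | intermediate
15 | 3-(tert-butyldimethylsilyloxy)-5-ethoxy-7,10β-dimethylbicyclo[5.3.0]deca-2,4,7-triene | C1C=C(O[Si](C)(C)C(C)(C)C)C2=C(OCC)CC(C)=CC[C@@]12C | intermediate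
16 | 5-ethoxy-7,10β-dimethylbicyclo[5.3.0]deca-1,4,7-trien-3-one | C1=CC(=O)C2=C(OCC)CC(C)=CC[C@@]12C | intermediate
17 | 5-ethoxy-7,10β-dimethyl-1α-(4,4,5,5-tetramethyl-1,3,2-dioxaborolan-2-yl)bicyclo[5.3.0]deca-4,7-dien-3-one (not isolated) | CC1(C)OB(OC1(C)C)[C@H]2CC(=O)C3=C(OCC)CC(C)=CC[C@@]23C | intermediate
18 | 5-ethoxy-1α-hydroxy-7,10β-dimethylbicyclo[5.3.0]deca-4,7-dien-3-one | O[C@H]1CC(=O)C2=C(OCC)CC(C)=CC[C@@]12C | intermediate
19 | 5-ethoxy-3α-isopropyl-7,10β-dimethylbicyclo[5.3.0]deca-4,7-diene-1α,3β-diol | O[C@H]1C[C@@](O)(C(C)C)C2=C(OCC)CC(C)=CC[C@@]12C | intermediate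
20 | 1α-acetoxy-5-ethoxy-3α-isopropyl-7,10β-dimethylbicyclo[5.3.0]deca-4,7-dien-3β-ol | CC(=O)O[C@H]1C[C@@](O)(C(C)C)C2=C(OCC)CC(C)=CC[C@@]12C | intermediate
21 | 1α-acetoxy-3β-hydroxy-3α-isopropyl-7,10β-dimethyl-4αH-bicyclo[5.3.0]dec-7-en-5-one | CC(=O)O[C@H]1C[C@@](O)(C(C)C)[C@@H]2C(=O)CC(C)=CC[C@@]12C | intermediate
22 | 1α-acetoxy-3α-isopropyl-7,10β-dimethyl-4αH-bicyclo[5.3.0]dec-7-ene-3β,5α-diol | CC(=O)O[C@H]1C[C@@](O)(C(C)C)[C@@H]2[C@@H](O)CC(C)=CC[C@@]12C | intermediate
23 | 4-hydroxybenzoic acid | O=C(O)c1ccc(O)cc1 | starting material
24 | tert-butyldimethylsilyl 4-(tert-butyldimethylsilyloxy)benzoate (not isolated) | CC(C)(C)[Si](C)(C)OC(=O)c1ccc(O[Si](C)(C)C(C)(C)C)cc1 | intermediate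
25 | 4-(tert-butyldimethylsilyloxy)benzoic acid | CC(C)(C)[Si](C)(C)Oc1ccc(cc1)C(=O)O | intermediate
26 | 4-(tert-butyldimethylsilyloxy)benzoyl chloride (not isolated) | CC(C)(C)[Si](C)(C)Oc1ccc(cc1)C(Cl)=O | intermediate
27 | 1α-acetoxy-3β-hydroxy-3α-isopropyl-7,10β-dimethyl-4αH-bicyclo[5.3.0]dec-7-en-5α-yl 4-(tert-butyldimethylsilyloxy)benzoate | CC(=O)O[C@H]1C[C@@](O)(C(C)C)[C@@H]2[C@@H](OC(=O)c3ccc(O[Si](C)(C)C(C)(C)C)cc3)CC(C)=CC[C@@]12C | intermediate
28 | 1α-acetoxy-3β-hydroxy-3α-isopropyl-7,10β-dimethyl-4αH-bicyclo[5.3.0]dec-7-en-5α-yl 4-hydroxybenzoate (CNP0275279.1) | CC(=O)O[C@H]1C[C@@](O)(C(C)C)[C@@H]2[C@@H](OC(=O)c3ccc(O)cc3)CC(C)=CC[C@@]12C | target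

**Step count and least certain steps**

Total: 18 steps. Longest linear sequence: 15 steps (6 → 28 through steps 3–15, 17 and 18); 14 steps from 1.

Step 6 (key step). Three things may go wrong. The enol ether may attack the unsubstituted vinyl terminus C9 of the carbenoid instead of the carbene carbon, and the resulting zwitterion may close to five-membered rings or to the seven-membered ring without stereochemical memory. The rearrangement may be slow because the C10 methyl is the inward substituent at a fully substituted terminus, and prolonged heating may open the push–pull cyclopropane heterolytically and erode enantiomeric purity. The sense or level of induction with a 1,1-disubstituted enol ether may depart from the styrene model. Fallback: the fallback sets out from 5 (with 9) and returns at 11. The annulation is run with the achiral, hindered carboxylate Rh2(O2CC7H15)4 in a hydrocarbon solvent, the setting least prone to attack at the vinyl terminus, and the crude cyclopropane is rearranged thermally to racemic 11. The racemate is resolved by preparative chromatography on a chiral stationary phase, which removes the enantiomer of 11 F1 and supplies 11 independent of any catalyst model.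

Step 14. The tertiary hydroxyl may be lost by ionisation or β-elimination (transposition to a C3=C4 enone), the C7=C8 bond may move into conjugation with the new ketone, or C4 may be protonated from the wrong face and fail to equilibrate. Fallback: from 20, N-bromosuccinimide in NaHCO3-buffered aqueous THF at 0 °C attacks the enol ether carbon C4 and water adds at C5, giving without any protic acid 1α-acetoxy-4α-bromo-3β-hydroxy-3α-isopropyl-7,10β-dimethylbicyclo[5.3.0]dec-7-en-5-one F2 (the configuration at C4 is of no consequence). SmI2 in THF–MeOH at −78 °C then cleaves the C–Br bond to the samarium enolate, which is protonated to 21, where the route is rejoined.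

Step 12. The secondary Grignard-derived reagent may enolise C2 or reduce the carbonyl by β-hydride transfer, or fail to add to the hindered, electron-rich vinylogous ester carbonyl. Fallback: from 18, the smaller sp2 nucleophile isopropenylmagnesium bromide with CeCl3, which has no β-hydride, adds from the same face to give 5-ethoxy-3α-isopropenyl-7,10β-dimethylbicyclo[5.3.0]deca-4,7-diene-1α,3β-diol F3. Hydrogenation with RhCl(PPh3)3 and H2 in benzene saturates only the 1,1-disubstituted olefin and gives 19.

Step 11. Conjugate addition may be slow at a β-carbon next to a quaternary centre in an enone whose carbonyl is deactivated by the ethoxy group, the new hydroxyl may be lost again by β-elimination during the basic oxidation, or some attack may occur from the methyl face. Fallback: from 16, nucleophilic epoxidation with t-BuOOH and DBU delivers oxygen to C1 from the α face and gives 1α,2α-epoxy-5-ethoxy-7,10β-dimethylbicyclo[5.3.0]deca-4,7-dien-3-one F4. SmI2 in THF–MeOH at −78 °C cleaves the C2–O bond of the epoxy ketone and gives 18.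

Step 15. Exchange of the hindered tertiary hydroxyl onto boron may be too slow for reduction to proceed, the seven-membered ring may hold C5 out of reach of the delivered hydride, or the aldol may dehydrate in acetic acid. Fallback: from 21, NaBH4 with CeCl3 in MeOH at −78 °C attacks from the open α face and gives the epimeric alcohol 1α-acetoxy-3α-isopropyl-7,10β-dimethyl-4αH-bicyclo[5.3.0]dec-7-ene-3β,5β-diol F5. Mitsunobu esterification of F5 with 25 (PPh3, diisopropyl azodicarboxylate, toluene) inverts C5 and gives 27 directly, so that the route is rejoined at 27 without passing through 22.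

Step 10. The acetic acid released may protodesilylate the dienol ether faster than palladation of the hindered silyl enol ether occurs. Fallback: from 15, tetrabutylammonium fluoride buffered with AcOH in THF at 0 °C unmasks the ketone 5-ethoxy-7,10β-dimethylbicyclo[5.3.0]deca-4,7-dien-3-one F6. Dehydrogenation with 2-iodoxybenzoic acid in DMSO at 70 °C, which proceeds by single-electron oxidation of the enol, introduces the C1=C2 bond and gives 16.

**Further compounds**

F1 | step 6 | enantiomer of 11 | C1CC(=O)C2=C(OCC)CC(C(=O)OC)=CC[C@]12C
F2 | step 14 | 1α-acetoxy-4α-bromo-3β-hydroxy-3α-isopropyl-7,10β-dimethylbicyclo[5.3.0]dec-7-en-5-one | CC(=O)O[C@H]1C[C@@](O)(C(C)C)[C@]2(Br)C(=O)CC(C)=CC[C@@]12C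
F3 | step 12 | 5-ethoxy-3α-isopropenyl-7,10β-dimethylbicyclo[5.3.0]deca-4,7-diene-1α,3β-diol | O[C@H]1C[C@@](O)(C(C)=C)C2=C(OCC)CC(C)=CC[C@@]12C
F4 | step 11 | 1α,2α-epoxy-5-ethoxy-7,10β-dimethylbicyclo[5.3.0]deca-4,7-dien-3-one | O1[C@H]2[C@@H]1C(=O)C3=C(OCC)CC(C)=CC[C@@]23C
F5 | step 15 | 1α-acetoxy-3α-isopropyl-7,10β-dimethyl-4αH-bicyclo[5.3.0]dec-7-ene-3β,5β-diol | CC(=O)O[C@H]1C[C@@](O)(C(C)C)[C@@H]2[C@H](O)CC(C)=CC[C@@]12C
F6 | step 10 | 5-ethoxy-7,10β-dimethylbicyclo[5.3.0]deca-4,7-dien-3-one | C1CC(=O)C2=C(OCC)CC(C)=CC[C@@]12C
A1 | alternative 1 | 5α-(tert-butyldimethylsilyloxy)-3α-isopropyl-7,10β-dimethyl-4αH-bicyclo[5.3.0]dec-7-ene-1α,3β-diol | O[C@H]1C[C@@](O)(C(C)C)[C@@H]2[C@@H](O[Si](C)(C)C(C)(C)C)CC(C)=CC[C@@]12C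
A2 | alternative 1 | 5-(tert-butyldimethylsilyloxy)-1,10-epoxy-3-isopropyl-7,10-dimethylcyclodeca-3,7-diene, both ring olefins and the oxirane cis | O1[C@H]2C/C(C(C)C)=C\[C@@H](O[Si](C)(C)C(C)(C)C)C/C(C)=C\C[C@@]12C
A3 | alternative 2 | 3β-hydroxy-3α-isopropyl-7,10β-dimethyl-1α-nitro-4αH-bicyclo[5.3.0]dec-6-en-5-one (C1 epimer arbitrary) | [O-][N+](=O)[C@H]1C[C@@](O)(C(C)C)[C@@H]2C(=O)C=C(C)CC[C@@]12C
A4 | alternative 2 | 3,6-dimethylcyclohepta-2,6-dien-1-one | O=C1C=C(C)CCC(C)=C1
A5 | alternative 2 | 4-methyl-1-nitropentan-3-one | CC(C)C(=O)CC[N+](=O)[O-]
A6 | alternative 3 | 1α-(tert-butyldimethylsilyloxy)-3α-isopropyl-7,10β-dimethyl-3β-(triethylsilyloxy)-4αH-bicyclo[5.3.0]dec-7-en-5α-ol | CC(C)(C)[Si](C)(C)O[C@H]1C[C@@](O[Si](CC)(CC)CC)(C(C)C)[C@@H]2[C@@H](O)CC(C)=CC[C@@]12C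
A7 | alternative 3 | cyclopentane-fused tetrahydropyran carrying tributylstannyl at C5 and isopropenyl at C8 (ether oxygen between C5 and C8; 1α-tert-butyldimethylsilyloxy, 3β-triethylsilyloxy, 3α-isopropyl, 10β-methyl) | CC(C)(C)[Si](C)(C)O[C@H]1C[C@@](O[Si](CC)(CC)CC)(C(C)C)[C@@H]2[C@@H]([Sn](CCCC)(CCCC)CCCC)O[C@H](C(C)=C)C[C@@]12C
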